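Flavanone numbering (O1, C2, C3, C4, C4a, C5–C8, C8a; ring B primed) is used for all intermediates, including the open-chain ones. Compound numbers are those of the steps and of the compound list.

## Analysis of the target

Compound 18 is a (2R,3R)-dihydroflavonol: a chroman-4-one in which the phloroglucinol-type ring A is fused to the dihydropyranone ring C. Ring B (3,4-dihydroxy-5-methoxyphenyl) sits on C2, a hydroxyl on C3, and a prenyl group on C6 between the C5 and C7 hydroxyls. The two stereocentres are adjacent and trans (H2 and H3 anti, aryl and hydroxyl both equatorial). This is the more stable relative arrangement, but the absolute configuration must come from a reagent or catalyst. The molecule is sensitive in several ways. The catechol-type ring B is oxidised easily in base, and the β-aryloxy ketone can open by loss of the O1 phenoxide, which scrambles C2 and, through the enol, C3. The α-ketol can be dehydrogenated to the flavonol. The prenyl group, flanked by two phenols, cyclises to a chromane under acid and rules out hydrogenolysis. Two problems dominate. The first is ring A regiochemistry: of the two hydroxyls ortho to the acyl carbon C4a, one must become O1 and the other the C5 hydroxyl, and this choice decides between the 6-prenyl and 8-prenyl series. The second is the enantioselective construction of the C2/C3 pair. The strategy rests on C3, an oxygen-bearing carbon between the C4 ketone and the oxygenated benzylic carbon C2. This α-alkoxy-β-oxy ketone pattern is what remains when an oxonium ylide of a diazomethyl ketone is trapped by an aldehyde.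

## Retrosynthetic reasoning

**18 back to 16 (protecting groups).** All five phenols of 18 are traced back to silyl ethers and the C3 hydroxyl to a 4-methoxybenzyl ether. Buffered fluoride then releases 18 from 17 in one non-acidic, non-basic operation, so the prenyl group is never exposed to acid and ring C never to base. The 4-methoxybenzyl group is taken off one step earlier (16 to 17) by a quinone oxidant, at a stage where no free phenol is present.

**16 back to 15 and 14 (O1–C2).** Ring C is opened at the O1–C2 bond. C2 is benzylic and carries a hydroxyl in 15, so the bond can be made by intramolecular etherification with inversion. The other ring bonds are poorer choices: C8a–O1 would need an aryl leaving group on an electron-rich ring, and C4–C4a an acylation next to a prenyl alkene. Because the closure inverts C2, the open-chain precursor must have the threo arrangement, (S) at the carbinol carbon and (R) at the ether carbon, to end as the trans-(2R,3R) product. Only the C8a oxygen may be free at this point. It is therefore the only phenol of 14 that carries a tert-butyldimethylsilyl ether, all others being triisopropylsilyl ethers, and 15 arises from 14 by selective cleavage of that one group.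

**14 back to 9, 11 and 12 (C2–C3 and C3–O).** The β-hydroxy-α-alkoxy ketone 14 is cut at the C2–C3 bond and at the C3–O bond. This gives three achiral pieces: the ring A diazomethyl ketone 9, the ring B aldehyde 11 and 4-methoxybenzyl alcohol 12. The gain is large: two bonds and both stereocentres in one convergent step, with the C3 oxygen arriving already protected. The forward reaction has to turn 9 into a metal carbene, let 12 add to it, and have the resulting ylide 13 intercepted by 11 inside a chiral acid before it collapses by proton transfer. Silyl ethers on both oxygens ortho to the acyl group are part of this design, because ordinary alkyl ethers there would capture the carbene.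

**9 back to 8 and 6.** The diazo group is introduced on the methyl ketone 6 by trifluoroacetylation to 8 and transfer of the diazo group from a sulfonyl azide with loss of the trifluoroacetyl unit. This uses the acetyl group that the starting material already carries and avoids an aryl carboxylic acid derivative.

**6 back to 1 and 2; 11 back to 10.** The three silyl ethers of 6 are put on one at a time (3 to 4 to 5 to 6), using the different environments of the three hydroxyls of 3. C7–OH is not hydrogen-bonded, C8a–OH is chelated but unhindered, and C5–OH is chelated and buttressed by the prenyl group. Compound 3 comes from C-prenylation of 1 with 2; the two free ring carbons of 1 are equivalent, so only one mono-C-prenyl product exists. Aldehyde 11 is the bis-silyl ether of 10.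

## Alternatives that were turned down

**Alternative 1:** Ring A is cut at C6–C7 and traced back to a monocyclic dihydropyranone that already holds ring C, ring B and both stereocentres: methyl 2-[(2R,3R)-2-[3-methoxy-4,5-bis(methoxymethoxy)phenyl]-3-(methoxymethoxy)-5-(5-methylhex-4-enoyl)-4-oxo-3,4-dihydro-2H-pyran-6-yl]acetate (A2).
- Forward key step: base forms the enolate at C6 of the 5-methylhex-4-enoyl ketone, which attacks the C7 ester of the acetate arm (Dieckmann-type closure). The cyclohexenedione enolises to the resorcinol, giving the 5,7-dihydroxy-6-prenyl tris-O-methoxymethyl dihydroflavonol A1.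
- For: the prenyl position is written into the chain, so neither the 6/8 question nor any phenol differentiation arises, and C5–OH and C7–OH appear unprotected. On ring A regiochemistry this plan is stronger than the chosen one, which must tell two ortho hydroxyls apart by selective silylation and desilylation.
- Against: A2 is a vinylogous ester and β-diketone with acidic hydrogens at C6, C8 and C3. The base needed for the condensation can deprotonate C3 and expel O1 from C2, or open the vinylogous ester, and both stereocentres are at risk exactly in the key step. A2 itself needs an enantioselective synthesis of a trans-2-aryl-3-alkoxy dihydropyranone followed by C-acylation at C4a, which is a long linear sequence. The final removal of methoxymethyl groups needs acid next to the prenyl resorcinol.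
- Comparison: the chosen strategy makes the stereocentres late, from achiral pieces, and never exposes them to base afterwards; it pays with three silylation steps.

**Alternative 2:** Ring C is cut at C4–C4a, leading to (2R,3R)-2-(tert-butyldimethylsilyloxy)-3-(3,4-diacetoxy-5-methoxyphenyl)-3-[4-(3-methylbut-2-en-1-yl)-3,5-bis(triisopropylsilyloxy)phenoxy]propanoic acid (A4).
- Forward key step: the activated carboxyl group acylates the arene carbon ortho to O1 (intramolecular Friedel–Crafts acylation) and closes ring C to the fully protected dihydroflavonol A3.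
- For: the aryloxy ring of A4 is symmetric about the O1–C6 axis, so both ortho carbons are the same and the prenyl group ends at C6 by symmetry. This is at least as good as the chosen route on regiochemistry and needs no differentiation of phenols. The stereocentres of A4 could come from a well-established asymmetric dihydroxylation or epoxidation of a cinnamate, which is more predictable than a three-component carbene reaction.
- Against: the acylating conditions meet a trisubstituted alkene, which can be protonated or attacked by the acylium ion. They also meet aryl silyl ethers and a benzylic C2–O1 ether that can ionise. An α-silyloxy acyl cation is destabilised and can lose carbon monoxide or pass through a ketene, which would epimerise C3. The site of acylation is flanked by O1 and a triisopropylsilyloxy group. Making A4 also requires an intermolecular displacement by a hindered phenol at a benzylic carbon with defined configuration.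
- Comparison: the chosen strategy closes ring C under neutral conditions that leave the alkene alone and forms the C2–C3 bond convergently; it gives up the regiocontrol by symmetry.

**Alternative 3:** Ring C is cut at O1–C2, as in the chosen plan, but C2 is activated by oxidation. The precursor is (2R)-2-(tert-butyldimethylsilyloxy)-1-[6-hydroxy-2,4-bis(methoxymethoxy)-3-(3-methylbut-2-en-1-yl)phenyl]-3-[4-hydroxy-3-methoxy-5-(methoxymethoxy)phenyl]propan-1-one (A6).
- Forward key step: anodic oxidation of the free 4'-phenol gives a para-quinone methide, the C8a hydroxyl adds to C2, and the 3-O-silyl dihydroflavonol A5 results.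
- For: only C3 has to be set beforehand. C2 follows under thermodynamic control, because the addition is reversible through the quinone methide and the diequatorial trans isomer is favoured. In robustness of the relative configuration this is stronger than an inversion at an electron-rich benzylic carbon. No stoichiometric oxidant is needed.
- Against: A6 contains a second electron-rich phenol (ring A with its free C8a hydroxyl) and a trisubstituted alkene, whose oxidation potentials lie close to that of the ring B phenol. The quinone methide has an acidic hydrogen at C3 between itself and the ketone; tautomerisation to the α-silyloxy chalcone would erase the only stereocentre. Ring B needs differentiated protection, C3 a separate asymmetric α-oxygenation of a hindered aryl ketone, and the end game needs acid next to the prenyl resorcinol.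
- Comparison: the chosen strategy sets both stereocentres and the C2–C3 bond in one step from three simple pieces and closes the ring without an oxidant; it depends on clean inversion at C2.

Key step: step 8

Assumption: the phosphoric acid is used as the antipode that gives the (2R,3S) adduct 14; the sense of induction cannot be derived safely for this substrate and is not assigned in advance.

Remark on the chemistry: "threo" is meant in the Fischer sense for the chain C4–C3–C2–C1' (the two oxygens on opposite sides), which is the syn arrangement in the zigzag drawing. In the propan-1-one numbering of 14, C2 is flavanone C3 and C3 is flavanone C2.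

## Route

Step 1
Reactants: 1 2,4,6-trihydroxyacetophenone; 2 prenyl bromide (1-bromo-3-methylbut-2-ene)
Product: 3 1-[2,4,6-trihydroxy-3-(3-methylbut-2-en-1-yl)phenyl]ethan-1-one
Conditions: DBU (1.0 equiv), 2 (0.9 equiv), THF, 0 °C to rt
Reagents that add atoms: none
Why: C-allylation of the ambident phloroglucinol phenoxide by the soft allylic bromide; the two free ring carbons of 1 are equivalent, so a single mono-C-prenyl product is possible, and a deficit of 2 limits double prenylation.

Step 2
Reactants: 3 1-[2,4,6-trihydroxy-3-(3-methylbut-2-en-1-yl)phenyl]ethan-1-one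
Product: 4 1-[2,6-dihydroxy-3-(3-methylbut-2-en-1-yl)-4-(triisopropylsilyloxy)phenyl]ethan-1-one
Conditions: TIPSCl (1.05 equiv), imidazole, CH2Cl2, 0 °C
Reagents that add atoms: triisopropylsilyl chloride, CC(C)[Si](Cl)(C(C)C)C(C)C
Why: Phenol silylation; the C7 hydroxyl (para to the acyl group) is the only one not locked in a hydrogen bond to the carbonyl and is the most acidic, so one equivalent of the bulky chloride should react there.

Step 3
Reactants: 4 1-[2,6-dihydroxy-3-(3-methylbut-2-en-1-yl)-4-(triisopropylsilyloxy)phenyl]ethan-1-one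
Product: 5 1-[6-(tert-butyldimethylsilyloxy)-2-hydroxy-3-(3-methylbut-2-en-1-yl)-4-(triisopropylsilyloxy)phenyl]ethan-1-one
Conditions: TBSCl (1.1 equiv), imidazole, DMF, 0 °C to rt
Reagents that add atoms: tert-butyldimethylsilyl chloride, CC(C)(C)[Si](C)(C)Cl
Why: Selective phenol silylation; of the two chelated ortho hydroxyls the one next to the ring hydrogen (the future O1) is far more accessible than the one buttressed between prenyl and acetyl groups, and after the first silylation the remaining hydroxyl holds the carbonyl hydrogen bond alone.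

Step 4
Reactants: 5 1-[6-(tert-butyldimethylsilyloxy)-2-hydroxy-3-(3-methylbut-2-en-1-yl)-4-(triisopropylsilyloxy)phenyl]ethan-1-one
Product: 6 1-[6-(tert-butyldimethylsilyloxy)-3-(3-methylbut-2-en-1-yl)-2,4-bis(triisopropylsilyloxy)phenyl]ethan-1-one
Conditions: TIPSOTf (1.3 equiv), 2,6-lutidine, CH2Cl2, 0 °C to rt
Reagents that add atoms: triisopropylsilyl trifluoromethanesulfonate, CC(C)[Si](OS(=O)(=O)C(F)(F)F)(C(C)C)C(C)C
Why: Phenol silylation of the last, hindered and chelated hydroxyl, which needs the silyl triflate; 2,6-lutidine is too weak a base to turn the methyl ketone into its silyl enol ether at this temperature.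

Step 5
Reactants: 6 1-[6-(tert-butyldimethylsilyloxy)-3-(3-methylbut-2-en-1-yl)-2,4-bis(triisopropylsilyloxy)phenyl]ethan-1-one
Product: 8 4,4,4-trifluoro-1-[6-(tert-butyldimethylsilyloxy)-3-(3-methylbut-2-en-1-yl)-2,4-bis(triisopropylsilyloxy)phenyl]butane-1,3-dione, via lithium enolate 7 (not isolated)
Conditions: LiHMDS (1.1 equiv), THF, −78 °C; CF3CO2CH2CF3 (1.2 equiv), −78 °C; cold 5% aq HCl work-up; crude product used directly
Reagents that add atoms: 2,2,2-trifluoroethyl trifluoroacetate, O=C(OCC(F)(F)F)C(F)(F)F
Why: Kinetic enolate formation and Claisen-type trifluoroacetylation with an activated ester; low temperature and short contact time should keep the flanking aryl silyl groups from migrating to the enolate.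

Step 6
Reactants: 8 4,4,4-trifluoro-1-[6-(tert-butyldimethylsilyloxy)-3-(3-methylbut-2-en-1-yl)-2,4-bis(triisopropylsilyloxy)phenyl]butane-1,3-dione
Product: 9 2-diazo-1-[6-(tert-butyldimethylsilyloxy)-3-(3-methylbut-2-en-1-yl)-2,4-bis(triisopropylsilyloxy)phenyl]ethan-1-one
Conditions: MsN3 (1.5 equiv), Et3N (1.5 equiv), H2O (1 equiv), MeCN, rt
Reagents that add atoms: methanesulfonyl azide, CS(=O)(=O)N=[N+]=[N-]
Why: Detrifluoroacetylative (Regitz-type) diazo transfer: the diketone enolate adds to the sulfonyl azide and the triazoline fragments with loss of the N-sulfonyl trifluoroacetamide, leaving the diazomethyl ketone; the mild amine base does not touch the aryl silyl ethers.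

Step 7
Reactants: 10 5-hydroxyvanillin (3,4-dihydroxy-5-methoxybenzaldehyde)
Product: 11 3-methoxy-4,5-bis(triisopropylsilyloxy)benzaldehyde
Conditions: TIPSOTf (2.4 equiv), 2,6-lutidine, CH2Cl2, 0 °C to rt
Reagents that add atoms: triisopropylsilyl trifluoromethanesulfonate, CC(C)[Si](OS(=O)(=O)C(F)(F)F)(C(C)C)C(C)C
Why: Silylation of both phenols, the triflate being needed for the second, flanked oxygen; silyl ethers are chosen for ring B so that every phenol of the final intermediate falls to fluoride in one step.

Step 8
Reactants: 9 2-diazo-1-[6-(tert-butyldimethylsilyloxy)-3-(3-methylbut-2-en-1-yl)-2,4-bis(triisopropylsilyloxy)phenyl]ethan-1-one; 11 3-methoxy-4,5-bis(triisopropylsilyloxy)benzaldehyde; 12 4-methoxybenzyl alcohol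
Product: 14 (2R,3S)-1-[6-(tert-butyldimethylsilyloxy)-3-(3-methylbut-2-en-1-yl)-2,4-bis(triisopropylsilyloxy)phenyl]-3-hydroxy-2-[(4-methoxybenzyl)oxy]-3-[3-methoxy-4,5-bis(triisopropylsilyloxy)phenyl]propan-1-one, via oxonium ylide 13 (not isolated)
Conditions: Rh2(OAc)4 (2 mol %), 3,3'-bis(2,4,6-triisopropylphenyl)-1,1'-binaphthyl-2,2'-diyl hydrogen phosphate (10 mol %, the enantiomer that delivers the (2R,3S) adduct), 11 (1.5 equiv), 12 (1.3 equiv), 4 Å MS, CH2Cl2, −20 °C, 9 added slowly by syringe pump
Reagents that add atoms: none
Why: Rh2(OAc)4 (divalent rhodium) decomposes 9 to an electrophilic rhodium carbene, which is captured by the hydroxyl oxygen of 12 to give the oxonium ylide 13, in equilibrium with its enol. The chiral phosphoric acid binds aldehyde 11 through its acidic proton and the ylide O–H through its phosphoryl oxygen, so that C–C bond formation to the activated carbonyl outruns the 1,2-proton shift that would end in plain O–H insertion. The closest known reaction type is the three-component coupling of diazo carbonyl compounds, alcohols and aldehydes or imines under dirhodium and chiral Brønsted acid co-catalysis (aldol- or Mannich-type ylide trapping). No ring is closed; the C3–O and C2–C3 bonds are formed. Both stereocentres arise in the trapping event: the relative (threo) configuration from the ordered, doubly hydrogen-bonded transition state, and the absolute configuration from the binaphthyl pocket of the acid. The step needs the carbene to choose the external alcohol: the bulky silyl ethers on both oxygens ortho to the acyl group block five-membered ylide formation there, the prenyl alkene could react only through a seven-membered cyclopropanation, and slow addition of 9 keeps carbene dimerisation down. It also needs trapping to beat proton transfer, which excess 11, low temperature and molecular sieves are meant to secure.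

Step 9
Reactants: 14 (2R,3S)-1-[6-(tert-butyldimethylsilyloxy)-3-(3-methylbut-2-en-1-yl)-2,4-bis(triisopropylsilyloxy)phenyl]-3-hydroxy-2-[(4-methoxybenzyl)oxy]-3-[3-methoxy-4,5-bis(triisopropylsilyloxy)phenyl]propan-1-one
Product: 15 (2R,3S)-3-hydroxy-1-[6-hydroxy-3-(3-methylbut-2-en-1-yl)-2,4-bis(triisopropylsilyloxy)phenyl]-2-[(4-methoxybenzyl)oxy]-3-[3-methoxy-4,5-bis(triisopropylsilyloxy)phenyl]propan-1-one
Conditions: TBAF (1.1 equiv), AcOH (1.2 equiv), THF, −20 to 0 °C
Reagents that add atoms: none
Why: Fluoride cleaves aryl silyl ethers in the order of phenoxide leaving-group ability and steric access, so the tert-butyldimethylsilyl ether ortho to the ketone should go well before any triisopropylsilyl ether; acetic acid protonates the phenoxide at once, so the β-hydroxy ketone sees no base (no retro-aldol, no epimerisation at C3).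

Step 10
Reactants: 15 (2R,3S)-3-hydroxy-1-[6-hydroxy-3-(3-methylbut-2-en-1-yl)-2,4-bis(triisopropylsilyloxy)phenyl]-2-[(4-methoxybenzyl)oxy]-3-[3-methoxy-4,5-bis(triisopropylsilyloxy)phenyl]propan-1-one
Product: 16 (2R,3R)-3-[(4-methoxybenzyl)oxy]-2-[3-methoxy-4,5-bis(triisopropylsilyloxy)phenyl]-6-(3-methylbut-2-en-1-yl)-5,7-bis(triisopropylsilyloxy)-2,3-dihydro-4H-chromen-4-one
Conditions: PPh3 (1.5 equiv), DIAD (1.5 equiv), THF (0.01 M), 0 °C to rt
Reagents that add atoms: none
Why: Intramolecular Mitsunobu etherification: the benzylic hydroxyl is activated on phosphorus and displaced by the C8a phenoxide in a 6-exo-tet SN2 closure with inversion, which turns the (S) carbinol carbon into (2R) and gives the trans ring; C3 is not involved and keeps its configuration, and dilution suppresses intermolecular alkylation.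

Step 11
Reactants: 16 (2R,3R)-3-[(4-methoxybenzyl)oxy]-2-[3-methoxy-4,5-bis(triisopropylsilyloxy)phenyl]-6-(3-methylbut-2-en-1-yl)-5,7-bis(triisopropylsilyloxy)-2,3-dihydro-4H-chromen-4-one
Product: 17 (2R,3R)-3-hydroxy-2-[3-methoxy-4,5-bis(triisopropylsilyloxy)phenyl]-6-(3-methylbut-2-en-1-yl)-5,7-bis(triisopropylsilyloxy)-2,3-dihydro-4H-chromen-4-one
Conditions: DDQ (1.5 equiv), CH2Cl2/pH 7 phosphate buffer (10:1), 0 °C to rt
Reagents that add atoms: none
Why: Oxidative cleavage of the 4-methoxybenzyl ether by hydride abstraction and hydrolysis of the oxocarbenium ion; no free phenol is present at this stage, and the prenyl alkene and the aryl silyl ethers should be inert.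

Step 12
Reactants: 17 (2R,3R)-3-hydroxy-2-[3-methoxy-4,5-bis(triisopropylsilyloxy)phenyl]-6-(3-methylbut-2-en-1-yl)-5,7-bis(triisopropylsilyloxy)-2,3-dihydro-4H-chromen-4-one
Product: 18 (2R,3R)-2-(3,4-dihydroxy-5-methoxyphenyl)-3,5,7-trihydroxy-6-(3-methylbut-2-en-1-yl)-2,3-dihydro-4H-chromen-4-one
Conditions: TBAF (6 equiv), AcOH (6 equiv), THF, 0 °C to rt, under argon; mildly acidic aqueous work-up
Reagents that add atoms: none
Why: Fluoride-mediated cleavage of all four aryl silyl ethers; the acetic acid buffer keeps the medium non-basic, so ring C should not open (C2 and C3 keep their configuration) and the catechol is not oxidised, and no acid strong enough to cyclise the prenyl group onto a neighbouring phenol is used.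

## Compound list

1 | 2,4,6-trihydroxyacetophenone | CC(=O)c1c(O)cc(O)cc1O | starting material
2 | prenyl bromide (1-bromo-3-methylbut-2-ene) | CC(C)=CCBr | starting material
3 | 1-[2,4,6-trihydroxy-3-(3-methylbut-2-en-1-yl)phenyl]ethan-1-one | CC(=O)c1c(O)cc(O)c(CC=C(C)C)c1O | intermediate
4 | 1-[2,6-dihydroxy-3-(3-methylbut-2-en-1-yl)-4-(triisopropylsilyloxy)phenyl]ethan-1-one | CC(=O)c1c(O)cc(O[Si](C(C)C)(C(C)C)C(C)C)c(CC=C(C)C)c1O | intermediate
5 | 1-[6-(tert-butyldimethylsilyloxy)-2-hydroxy-3-(3-methylbut-2-en-1-yl)-4-(triisopropylsilyloxy)phenyl]ethan-1-one | CC(=O)c1c(O[Si](C)(C)C(C)(C)C)cc(O[Si](C(C)C)(C(C)C)C(C)C)c(CC=C(C)C)c1O | intermediate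
6 | 1-[6-(tert-butyldimethylsilyloxy)-3-(3-methylbut-2-en-1-yl)-2,4-bis(triisopropylsilyloxy)phenyl]ethan-1-one | CC(=O)c1c(O[Si](C)(C)C(C)(C)C)cc(O[Si](C(C)C)(C(C)C)C(C)C)c(CC=C(C)C)c1O[Si](C(C)C)(C(C)C)C(C)C | intermediate
7 | lithium enolate of 6 (lithium 1-arylethen-1-olate) | [Li+].[O-]C(=C)c1c(O[Si](C)(C)C(C)(C)C)cc(O[Si](C(C)C)(C(C)C)C(C)C)c(CC=C(C)C)c1O[Si](C(C)C)(C(C)C)C(C)C | intermediate
8 | 4,4,4-trifluoro-1-[6-(tert-butyldimethylsilyloxy)-3-(3-methylbut-2-en-1-yl)-2,4-bis(triisopropylsilyloxy)phenyl]butane-1,3-dione | O=C(CC(=O)C(F)(F)F)c1c(O[Si](C)(C)C(C)(C)C)cc(O[Si](C(C)C)(C(C)C)C(C)C)c(CC=C(C)C)c1O[Si](C(C)C)(C(C)C)C(C)C | intermediate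
9 | 2-diazo-1-[6-(tert-butyldimethylsilyloxy)-3-(3-methylbut-2-en-1-yl)-2,4-bis(triisopropylsilyloxy)phenyl]ethan-1-one | [N-]=[N+]=CC(=O)c1c(O[Si](C)(C)C(C)(C)C)cc(O[Si](C(C)C)(C(C)C)C(C)C)c(CC=C(C)C)c1O[Si](C(C)C)(C(C)C)C(C)C | intermediate
10 | 5-hydroxyvanillin (3,4-dihydroxy-5-methoxybenzaldehyde) | COc1cc(C=O)cc(O)c1O | starting material
11 | 3-methoxy-4,5-bis(triisopropylsilyloxy)benzaldehyde | COc1cc(C=O)cc(O[Si](C(C)C)(C(C)C)C(C)C)c1O[Si](C(C)C)(C(C)C)C(C)C | intermediate
12 | 4-methoxybenzyl alcohol | COc1ccc(CO)cc1 | starting material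
13 | oxonium ylide from the carbene of 9 and 12 | CC(C)=CCc1c(O[Si](C(C)C)(C(C)C)C(C)C)cc(O[Si](C)(C)C(C)(C)C)c(C(=O)[CH-][OH+]Cc2ccc(OC)cc2)c1O[Si](C(C)C)(C(C)C)C(C)C | intermediate
14 | (2R,3S)-1-[6-(tert-butyldimethylsilyloxy)-3-(3-methylbut-2-en-1-yl)-2,4-bis(triisopropylsilyloxy)phenyl]-3-hydroxy-2-[(4-methoxybenzyl)oxy]-3-[3-methoxy-4,5-bis(triisopropylsilyloxy)phenyl]propan-1-one | CC(C)=CCc1c(O[Si](C(C)C)(C(C)C)C(C)C)cc(O[Si](C)(C)C(C)(C)C)c(C(=O)[C@H](OCc2ccc(OC)cc2)[C@@H](O)c2cc(OC)c(O[Si](C(C)C)(C(C)C)C(C)C)c(O[Si](C(C)C)(C(C)C)C(C)C)c2)c1O[Si](C(C)C)(C(C)C)C(C)C | intermediate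
15 | (2R,3S)-3-hydroxy-1-[6-hydroxy-3-(3-methylbut-2-en-1-yl)-2,4-bis(triisopropylsilyloxy)phenyl]-2-[(4-methoxybenzyl)oxy]-3-[3-methoxy-4,5-bis(triisopropylsilyloxy)phenyl]propan-1-one | CC(C)=CCc1c(O[Si](C(C)C)(C(C)C)C(C)C)cc(O)c(C(=O)[C@H](OCc2ccc(OC)cc2)[C@@H](O)c2cc(OC)c(O[Si](C(C)C)(C(C)C)C(C)C)c(O[Si](C(C)C)(C(C)C)C(C)C)c2)c1O[Si](C(C)C)(C(C)C)C(C)C | intermediate
16 | (2R,3R)-3-[(4-methoxybenzyl)oxy]-2-[3-methoxy-4,5-bis(triisopropylsilyloxy)phenyl]-6-(3-methylbut-2-en-1-yl)-5,7-bis(triisopropylsilyloxy)-2,3-dihydro-4H-chromen-4-one | COc1cc([C@H]2Oc3cc(O[Si](C(C)C)(C(C)C)C(C)C)c(CC=C(C)C)c(O[Si](C(C)C)(C(C)C)C(C)C)c3C(=O)[C@@H]2OCc4ccc(OC)cc4)cc(O[Si](C(C)C)(C(C)C)C(C)C)c1O[Si](C(C)C)(C(C)C)C(C)C | intermediate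
17 | (2R,3R)-3-hydroxy-2-[3-methoxy-4,5-bis(triisopropylsilyloxy)phenyl]-6-(3-methylbut-2-en-1-yl)-5,7-bis(triisopropylsilyloxy)-2,3-dihydro-4H-chromen-4-one | COc1cc([C@H]2Oc3cc(O[Si](C(C)C)(C(C)C)C(C)C)c(CC=C(C)C)c(O[Si](C(C)C)(C(C)C)C(C)C)c3C(=O)[C@@H]2O)cc(O[Si](C(C)C)(C(C)C)C(C)C)c1O[Si](C(C)C)(C(C)C)C(C)C | intermediate
18 | (2R,3R)-2-(3,4-dihydroxy-5-methoxyphenyl)-3,5,7-trihydroxy-6-(3-methylbut-2-en-1-yl)-2,3-dihydro-4H-chromen-4-one | COc1cc([C@H]2Oc3cc(O)c(CC=C(C)C)c(O)c3C(=O)[C@@H]2O)cc(O)c1O | target

## Step count and least certain steps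

Total: 12 steps. Longest linear sequence: 11 steps (steps 1 to 6 and 8 to 12); step 7 is the one-step side branch to the aldehyde.

**Step 8 (key step).**
- What may go wrong: the ylide 13 undergoes the 1,2-proton shift before it meets the aldehyde, so that plain O–H insertion takes over. This is likely because 11 is not an electron-poor aldehyde and the acyl group of 9 is shielded by two silyloxy groups. A second concern is weak facial discrimination by the acid with a carbene that carries only an acyl substituent.
- Fallback (sets out from 9, returns at 14): the bond formations are separated. Compound 9 would be treated with Rh2(OAc)4 and 12 alone, which should give the O–H insertion product 2-[(4-methoxybenzyl)oxy]-1-[6-(tert-butyldimethylsilyloxy)-3-(3-methylbut-2-en-1-yl)-2,4-bis(triisopropylsilyloxy)phenyl]ethan-1-one F1. A syn-selective boron aldol addition of F1 to 11 would follow (enolisation with a diisopinocampheylboron triflate and iPr2NEt in CH2Cl2 at −78 °C, chair transition state, oxidative work-up). The antipode of the boron reagent would be chosen for the (2R,3S) series, and the route is rejoined at 14.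

**Step 3.**
- What may go wrong: silylation at the wrong ortho hydroxyl (C5–O instead of C8a–O) or at both, because the two chelated hydroxyls differ only in their second neighbour.
- Fallback (sets out from 1, returns at 6): the free hydroxyl is defined by a rearrangement instead of by selective silylation. Compound 1 would be bis-silylated (TIPSCl, imidazole, DMF) to 1-[2-hydroxy-4,6-bis(triisopropylsilyloxy)phenyl]ethan-1-one F2, which is unambiguous because 1 is symmetric. The remaining chelated hydroxyl would be O-prenylated under Mitsunobu conditions with 3-methylbut-2-en-1-ol (PPh3, DIAD, THF) to 1-[2-(3-methylbut-2-en-1-yloxy)-4,6-bis(triisopropylsilyloxy)phenyl]ethan-1-one F3. Heating F3 in N,N-diethylaniline should bring about the para-Claisen–Cope rearrangement, which places the prenyl group between the two silyloxy groups and frees the future O1 hydroxyl in 1-[6-hydroxy-3-(3-methylbut-2-en-1-yl)-2,4-bis(triisopropylsilyloxy)phenyl]ethan-1-one F4. Silylation of F4 with TBSCl and imidazole gives 6.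

**Step 5.**
- What may go wrong: migration of a flanking aryl silyl group to the enolate oxygen or carbon, or incomplete enolisation of the twisted, doubly ortho-substituted ketone.
- Fallback (sets out from 6, returns at 9): the strong base is avoided. Condensation of 6 with N,N-dimethylformamide dimethyl acetal (toluene, 100 °C) would give the enaminone (E)-3-(dimethylamino)-1-[6-(tert-butyldimethylsilyloxy)-3-(3-methylbut-2-en-1-yl)-2,4-bis(triisopropylsilyloxy)phenyl]prop-2-en-1-one F5. Treatment of F5 with 4-methylbenzenesulfonyl azide (MeCN, rt) should give 9 directly by cycloaddition and fragmentation, with loss of the N-sulfonyl formamidine. Steps 5 and 6 are bypassed.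

**Step 9.**
- What may go wrong: concurrent loss of the C7 triisopropylsilyl ether, which is also activated by the ketone, or retro-aldol cleavage if the phenoxide is not protonated fast enough.
- Fallback (sets out from 14, returns at 16): the selectivity between the C8a and C7 ethers is made irrelevant. With about 2.2 equiv of buffered fluoride both are removed on purpose; the doubly flanked C5 ether and the ring B ethers on their electron-rich ring should persist. This gives (2R,3S)-1-[4,6-dihydroxy-3-(3-methylbut-2-en-1-yl)-2-(triisopropylsilyloxy)phenyl]-3-hydroxy-2-[(4-methoxybenzyl)oxy]-3-[3-methoxy-4,5-bis(triisopropylsilyloxy)phenyl]propan-1-one F6. Mitsunobu closure at high dilution can involve only the C8a hydroxyl and should give (2R,3R)-7-hydroxy-3-[(4-methoxybenzyl)oxy]-2-[3-methoxy-4,5-bis(triisopropylsilyloxy)phenyl]-6-(3-methylbut-2-en-1-yl)-5-(triisopropylsilyloxy)-2,3-dihydro-4H-chromen-4-one F7. Re-silylation of the C7 phenol of F7 (TIPSCl, imidazole) leads to 16.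

**Step 10.**
- What may go wrong: elimination of the activated β-hydroxyl toward the α-alkoxy enone, or ionisation at the electron-rich benzylic carbon with loss of the inversion.
- Fallback (sets out from 15, returns at 16): ionisation is used instead of avoided. Catalytic p-toluenesulfonic acid in CH2Cl2/hexafluoroisopropanol at 0 °C would generate the benzylic cation, stabilised by ring B, and the C8a hydroxyl would add to it. The C3 substituent should direct the closure to the diequatorial trans isomer 16 whatever the configuration of the carbinol carbon. No compound outside the compound list would be made (entry F0). Any C2 epimer carried forward would be expected to revert to the trans series once the 4'-hydroxyl is free in 18, since C3 is fixed.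

## Further compounds

F1 | step 8 | 2-[(4-methoxybenzyl)oxy]-1-[6-(tert-butyldimethylsilyloxy)-3-(3-methylbut-2-en-1-yl)-2,4-bis(triisopropylsilyloxy)phenyl]ethan-1-one | COc1ccc(COCC(=O)c2c(O[Si](C)(C)C(C)(C)C)cc(O[Si](C(C)C)(C(C)C)C(C)C)c(CC=C(C)C)c2O[Si](C(C)C)(C(C)C)C(C)C)cc1
F2 | step 3 | 1-[2-hydroxy-4,6-bis(triisopropylsilyloxy)phenyl]ethan-1-one | CC(=O)c1c(O)cc(O[Si](C(C)C)(C(C)C)C(C)C)cc1O[Si](C(C)C)(C(C)C)C(C)C
F3 | step 3 | 1-[2-(3-methylbut-2-en-1-yloxy)-4,6-bis(triisopropylsilyloxy)phenyl]ethan-1-one | CC(=O)c1c(OCC=C(C)C)cc(O[Si](C(C)C)(C(C)C)C(C)C)cc1O[Si](C(C)C)(C(C)C)C(C)C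
F4 | step 3 | 1-[6-hydroxy-3-(3-methylbut-2-en-1-yl)-2,4-bis(triisopropylsilyloxy)phenyl]ethan-1-one | CC(=O)c1c(O)cc(O[Si](C(C)C)(C(C)C)C(C)C)c(CC=C(C)C)c1O[Si](C(C)C)(C(C)C)C(C)C
F5 | step 5 | (E)-3-(dimethylamino)-1-[6-(tert-butyldimethylsilyloxy)-3-(3-methylbut-2-en-1-yl)-2,4-bis(triisopropylsilyloxy)phenyl]prop-2-en-1-one | CN(C)/C=C/C(=O)c1c(O[Si](C)(C)C(C)(C)C)cc(O[Si](C(C)C)(C(C)C)C(C)C)c(CC=C(C)C)c1O[Si](C(C)C)(C(C)C)C(C)C
F6 | step 9 | (2R,3S)-1-[4,6-dihydroxy-3-(3-methylbut-2-en-1-yl)-2-(triisopropylsilyloxy)phenyl]-3-hydroxy-2-[(4-methoxybenzyl)oxy]-3-[3-methoxy-4,5-bis(triisopropylsilyloxy)phenyl]propan-1-one | CC(C)=CCc1c(O)cc(O)c(C(=O)[C@H](OCc2ccc(OC)cc2)[C@@H](O)c2cc(OC)c(O[Si](C(C)C)(C(C)C)C(C)C)c(O[Si](C(C)C)(C(C)C)C(C)C)c2)c1O[Si](C(C)C)(C(C)C)C(C)C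
F7 | step 9 | (2R,3R)-7-hydroxy-3-[(4-methoxybenzyl)oxy]-2-[3-methoxy-4,5-bis(triisopropylsilyloxy)phenyl]-6-(3-methylbut-2-en-1-yl)-5-(triisopropylsilyloxy)-2,3-dihydro-4H-chromen-4-one | COc1cc([C@H]2Oc3cc(O)c(CC=C(C)C)c(O[Si](C(C)C)(C(C)C)C(C)C)c3C(=O)[C@@H]2OCc4ccc(OC)cc4)cc(O[Si](C(C)C)(C(C)C)C(C)C)c1O[Si](C(C)C)(C(C)C)C(C)C
F0 | step 10 | none | none
A1 | alternative 1 | (2R,3R)-5,7-dihydroxy-2-[3-methoxy-4,5-bis(methoxymethoxy)phenyl]-3-(methoxymethoxy)-6-(3-methylbut-2-en-1-yl)-2,3-dihydro-4H-chromen-4-one | COc1cc([C@H]2Oc3cc(O)c(CC=C(C)C)c(O)c3C(=O)[C@@H]2OCOC)cc(OCOC)c1OCOC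
A2 | alternative 1 | methyl 2-[(2R,3R)-2-[3-methoxy-4,5-bis(methoxymethoxy)phenyl]-3-(methoxymethoxy)-5-(5-methylhex-4-enoyl)-4-oxo-3,4-dihydro-2H-pyran-6-yl]acetate | COc1cc([C@H]2OC(CC(=O)OC)=C(C(=O)CCC=C(C)C)C(=O)[C@@H]2OCOC)cc(OCOC)c1OCOC
A3 | alternative 2 | (2R,3R)-3-(tert-butyldimethylsilyloxy)-2-(3,4-diacetoxy-5-methoxyphenyl)-6-(3-methylbut-2-en-1-yl)-5,7-bis(triisopropylsilyloxy)-2,3-dihydro-4H-chromen-4-one | COc1cc([C@H]2Oc3cc(O[Si](C(C)C)(C(C)C)C(C)C)c(CC=C(C)C)c(O[Si](C(C)C)(C(C)C)C(C)C)c3C(=O)[C@@H]2O[Si](C)(C)C(C)(C)C)cc(OC(C)=O)c1OC(C)=O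
A4 | alternative 2 | (2R,3R)-2-(tert-butyldimethylsilyloxy)-3-(3,4-diacetoxy-5-methoxyphenyl)-3-[4-(3-methylbut-2-en-1-yl)-3,5-bis(triisopropylsilyloxy)phenoxy]propanoic acid | COc1cc([C@@H](Oc2cc(O[Si](C(C)C)(C(C)C)C(C)C)c(CC=C(C)C)c(O[Si](C(C)C)(C(C)C)C(C)C)c2)[C@@H](O[Si](C)(C)C(C)(C)C)C(O)=O)cc(OC(C)=O)c1OC(C)=O
A5 | alternative 3 | (2R,3R)-3-(tert-butyldimethylsilyloxy)-2-[4-hydroxy-3-methoxy-5-(methoxymethoxy)phenyl]-5,7-bis(methoxymethoxy)-6-(3-methylbut-2-en-1-yl)-2,3-dihydro-4H-chromen-4-one | COc1cc([C@H]2Oc3cc(OCOC)c(CC=C(C)C)c(OCOC)c3C(=O)[C@@H]2O[Si](C)(C)C(C)(C)C)cc(OCOC)c1O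
A6 | alternative 3 | (2R)-2-(tert-butyldimethylsilyloxy)-1-[6-hydroxy-2,4-bis(methoxymethoxy)-3-(3-methylbut-2-en-1-yl)phenyl]-3-[4-hydroxy-3-methoxy-5-(methoxymethoxy)phenyl]propan-1-one | COc1cc(C[C@@H](O[Si](C)(C)C(C)(C)C)C(=O)c2c(O)cc(OCOC)c(CC=C(C)C)c2OCOC)cc(OCOC)c1O
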